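The data stem from a simulated flask from invented constants, and the scatter is random.

The easy mistake with this flask is to watch the base, which differs between Sunday's and Monday's, and to leave unreckoned the protic impurity, which is the same in both.

common to all: starting material 0.10 M; partner 1.05 equiv
- winter: base 0.062 equiv; protic impurity 0.050 M; run made earlier
- dusk: base 0.089 equiv; protic impurity 0.050 M; run made earlier
- Sunday's: base 0.0650 equiv; protic impurity 0.0500 M; time 25 h
- Monday's: base 0.0500 equiv; protic impurity 0.0500 M; time 25 h

| run | time / h | starting material / % | product / % |
|---|---|---|---|
| winter | 2.00 | 85.8 | 0 |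
| winter | 4.00 | 76.3 | 0.1 |
| winter | 5.00 | 70.5 | 1.0 |
| winter | 8.00 | 63.2 | 1.0 |
| winter | 10.0 | 61.0 | 2.2 |
| winter | 12.0 | 57.5 | 1.0 |
| dusk | 0.667 | 95.3 | 0 |
| dusk | 2.00 | 85.6 | 0.2 |
| dusk | 4.00 | 76.0 | 0 |
| dusk | 5.00 | 69.8 | 1.2 |
| dusk | 8.00 | 63.2 | 1.9 |
| dusk | 10.0 | 61.7 | 0.3 |
| dusk | 12.0 | 56.7 | 1.5 |

(each reading ± 1 percentage point)



* part of the starting material that has reacted at the end, Sunday's
* part of the starting material that has reacted at the end, Monday's
* what raising the equivalents of base from its lowest to its highest value here does to the part of the starting material that has reacted (changes below 5 percentage points count as none) (no change / it rises / it falls)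

The first speaker at the meeting reported that the winter run had lost 42.5% of its starting material by 12.0 h and the dusk run 43.3%, although their base stood at 0.062 equiv and 0.089 equiv, while product read 1.0% and 1.5%, so she treated the two curves as one.

The second speaker proposed freezing one thing: if starting material is lost one-for-one to the impurity, whose share of the charge is 50.0%, then starting material minus impurity, as fractions of that charge, stays at 50.0%.

The first speaker objected that this was a guess, so she took the mean fraction of starting material left at 5.00 h in the two runs, 70.2%, and put it through the second-order rate law to read the pairing rate, the rate constant of starting material with impurity times the starting-material charge, as 0.222 h⁻¹. That rate returned 57.6% left at 12.0 h, against the 57.5% read in the winter run.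

Run to 25 h, it left 1.61% of the charge as impurity, so the meeting's reckoning was 48.4% reacted in both flasks, with the caution that Monday's 0.0500 equiv of base lies below both runs.

The forecast differs slightly, giving 51% and 51% with no change, and holding that “By 25 h the plateau is essentially reached”.

The flasks give 49.2% on Sunday's and 49.2% on Monday's, and the base range shows no change, a change of 0 percentage points. Sunday's flask holds 47.7% quenched substrate beside 1.48% product at 25.0 h. The pairing rate had put the impurity left in Sunday's at 3.22% of its own charge, and the flask shows 4.63%.

    starting material + partner + by-product → product + 2 by-product (k = 0.520 L² mol⁻² min⁻¹)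
    starting material + partner → product + by-product (k = 5.70 × 10⁻⁴ L mol⁻¹ min⁻¹)
    base + by-product ⇌ salt, settled at all times (K = 13000 L mol⁻¹)
    partner + by-product ⇌ idle adduct, settled at all times (K = 870 L mol⁻¹)
    partner → decomposed reagent (k = 0.00300 min⁻¹)
    starting material + protic impurity → quenched substrate (k = 0.0330 L mol⁻¹ min⁻¹)

A neighbour of Sunday's charged with 0.060 M of starting material has a share of 83.3% and a pairing rate of 0.133 h⁻¹, which give 68.0% reacted at 25 h. The computed flask gives 66.7%.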